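Ring A is cut at C4a–C5 and C8–C8a. Its run C5(H)–C6(CO2Me)–C7(OMe)–C8(OH) is a methyl-oxaloacetate chain in disguise, and C4 with C11–C15 is the skeleton of (S)-citronellal. One anionic Michael–Dieckmann operation therefore joins a sulfonyl diester (C5–C8) to a citronellal-derived cyclohexenone (C1–C4, C4a, C8a; 4S,11S). It forms both bonds, expels sulfinate and delivers aromatic ring A with C8–OH, C7–OMe and C6–CO2Me already differentiated. The precursors are enone 4, made in one operation from citronellal and methyl vinyl ketone, and allyl sulfone 10, made in four steps from dimethyl oxalate and methyl propanoate. C15 and C1 are set afterwards.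

Key step: step 6

Remarks on the chemistry
- Atom labels: C1 = ring-B CH carrying methyl C20; C2, C3 = ring-B CH2; C4 = ring-B CH carrying the side chain; C4a, C8a = fusion carbons bonded to C4 and C1; C5 = aromatic CH; C6, C7, C8 = aromatic carbons carrying CO2Me, OMe and OH; C11 = side-chain CH(CH3) on C4; C12–C14 = CH2; C15 = CH(CH3); C16 = CH2OH. Ring A is the arene, ring B the saturated ring.
- Stereochemical reading of the target: C1 R, C4 S, C11 S, C15 S; the C1 methyl and the C4 side chain are trans on ring B. The structures of the key-step partners and product agree with this reading, so none is altered.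
- Geometry: 8, 9 and 10 are drawn as the isomer with the C5 carbon cis to the C8 ester (Z for 8, E for 9 and 10 only because the CIP ranking changes). This is the isomer expected from the chelated enol of 7 and the only one that allows six-membered closure. Isomer mixtures remain usable because the anion of 10 rotates about C6–C7.
- Assumption: the facial sense known for ruthenium–BINAP hydrogenation of geraniol-type allylic alcohols carries over to the 2-methylalk-2-en-1-ol 15.
- Assumption: (S)-citronellal of high enantiomeric purity is purchased.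
- Protecting-group logic: from step 7 the phenol is carried as a tert-butyl carbonate. It is inert in steps 8–10 and is itself the trigger of the final methylation, so no separate deprotection is needed.

Step 1
Reactants: 1 (S)-citronellal; 2 methyl vinyl ketone
Product: 4 (4S)-4-[(2S)-6-methylhept-5-en-2-yl]cyclohex-2-en-1-one, via keto aldehyde 3 (not isolated)
Conditions: (S)-2-[methoxy(diphenyl)methyl]pyrrolidine (5 mol %), ethyl 3,4-dihydroxybenzoate (20 mol %), neat, 4 °C; evaporate; LiOH (0.3 equiv), iPrOH, rt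
Reagents that add atoms: none
Why: Enamine-catalysed Michael addition to the vinyl ketone followed by mild base-induced intramolecular aldol condensation; in the E-enamine the methoxydiphenylmethyl arm of the (S)-catalyst screens one face, so the acceptor adds to the other and C4 is set as S under reagent control, while C11 comes unchanged from (S)-citronellal.

Step 2
Reactants: 5 dimethyl oxalate; 6 methyl propanoate
Product: 7 dimethyl 2-methyl-3-oxobutanedioate
Conditions: NaOMe, THF, 0 °C → rt; 1 M HCl
Reagents that add atoms: none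
Why: Crossed Claisen condensation in which the oxalate, having no alpha hydrogen and the more electrophilic carbonyl, acylates the propanoate enolate, the product being held as its stabilised enolate until acidification.

Step 3
Reactants: 7 dimethyl 2-methyl-3-oxobutanedioate
Product: 8 dimethyl (2Z)-2-methoxy-3-methylbut-2-enedioate
Conditions: TMSCHN2, PhMe–MeOH, 0 °C → rt
Reagents that add atoms: trimethylsilyldiazomethane, C[Si](C)(C)C=[N+]=[N-]
Why: Diazoalkane O-methylation of the acidic hydrogen-bonded enol of the oxalyl ester, which gives the enol ether on oxygen and keeps the geometry of the chelated enol (OMe cis to the C6 ester).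

Step 4
Reactants: 8 dimethyl (2Z)-2-methoxy-3-methylbut-2-enedioate
Product: 9 dimethyl (2E)-2-(bromomethyl)-3-methoxybut-2-enedioate
Conditions: NBS, AIBN (cat.), PhCF3, reflux
Reagents that add atoms: N-bromosuccinimide, O=C1CCC(=O)N1Br
Why: Wohl–Ziegler bromination, since the methyl group on the electron-poor push–pull alkene carries the only allylic C–H bonds and the alkene is too deactivated for ionic addition.

Step 5
Reactants: 9 dimethyl (2E)-2-(bromomethyl)-3-methoxybut-2-enedioate
Product: 10 dimethyl (2E)-2-methoxy-3-[(phenylsulfonyl)methyl]but-2-enedioate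
Conditions: PhSO2Na, DMF, rt
Reagents that add atoms: sodium benzenesulfinate, [Na+].[O-]S(=O)c1ccccc1
Why: SN2 displacement of the primary allylic bromide by the sulfur atom of the sulfinate in a dipolar aprotic solvent, SN2' attack being blocked because the far alkene carbon is fully substituted.

Step 6
Reactants: 4 (4S)-4-[(2S)-6-methylhept-5-en-2-yl]cyclohex-2-en-1-one; 10 dimethyl (2E)-2-methoxy-3-[(phenylsulfonyl)methyl]but-2-enedioate
Product: 13 methyl (8S)-4-hydroxy-3-methoxy-8-[(2S)-6-methylhept-5-en-2-yl]-5-oxo-5,6,7,8-tetrahydronaphthalene-2-carboxylate, via Michael adduct 11 (not isolated), via sulfonyl diketone 12 (not isolated)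
Conditions: 10 (1.2 equiv), LiOtBu (1.1 equiv), THF, −78 °C; add 4, → 0 °C; LiOtBu (2 equiv), → 50 °C; 1 M HCl
Reagents that add atoms: none
Why: Proposed new method: LiOtBu removes a CH2 proton of 10 (alpha to the sulfone and vinylogous to the C8 ester), the soft delocalised anion adds through C5 to C4a of enone 4, the resulting C8a enolate is acylated by the C8 ester with loss of methoxide, and after enolisation of the beta-diketone towards C8 the C4a hydrogen and benzenesulfinate from C5 are lost (E1cB), so ring A becomes aromatic without an oxidant. The closest known reaction type is the Hauser–Kraus annulation of sulfonyl phthalide or sulfonyl toluate anions with cyclohexenones; what is new is the acyclic push–pull allyl sulfone as donor. Ring A closes in a 6-exo-trig Dieckmann mode, which is open because C5 and the C8 ester sit cis on C6=C7 and the anion can rotate about C6–C7 if they do not. No stereocentre is created, since the transient centres at C4a, C5 and C8a are erased on aromatisation, and C4 is kept because the enone meets only the preformed, weakly basic anion and has been consumed before more base is added. The step needs C5 and not C7 to attack (C7 is fully substituted and only the C5 adduct keeps the captodative alkene), 1,4- and not 1,2-addition (stabilised anion, 1,2-adduct reverts), and acylation by the C8 and not the C6 ester (the C6 ester is a deactivated vinylogous carbonate and would give a strained alkylidene cyclopentanone, whereas the six-membered product drains irreversibly to the phenol).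

Step 7
Reactants: 13 methyl (8S)-4-hydroxy-3-methoxy-8-[(2S)-6-methylhept-5-en-2-yl]-5-oxo-5,6,7,8-tetrahydronaphthalene-2-carboxylate
Product: 14 methyl (8S)-4-[(tert-butoxycarbonyl)oxy]-3-methoxy-8-[(2S)-6-methylhept-5-en-2-yl]-5-oxo-5,6,7,8-tetrahydronaphthalene-2-carboxylate
Conditions: Boc2O, iPr2NEt, DMAP (cat.), CH2Cl2, rt
Reagents that add atoms: di-tert-butyl dicarbonate, CC(C)(C)OC(=O)OC(=O)OC(C)(C)C
Why: DMAP-catalysed acylation of the chelated phenol, the only hydroxyl group present, gives the aryl tert-butyl carbonate that shields the phenol from oxidants and later serves as the relay leaving group.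

Step 8
Reactants: 14 methyl (8S)-4-[(tert-butoxycarbonyl)oxy]-3-methoxy-8-[(2S)-6-methylhept-5-en-2-yl]-5-oxo-5,6,7,8-tetrahydronaphthalene-2-carboxylate
Product: 15 methyl (8S)-4-[(tert-butoxycarbonyl)oxy]-8-[(2S,5E)-7-hydroxy-6-methylhept-5-en-2-yl]-3-methoxy-5-oxo-5,6,7,8-tetrahydronaphthalene-2-carboxylate
Conditions: SeO2 (0.5 equiv), tBuOOH, salicylic acid (cat.), CH2Cl2, rt
Reagents that add atoms: selenium dioxide, O=[Se]=O; tert-butyl hydroperoxide, CC(C)(C)OO
Why: SeO2/tBuOOH allylic oxidation (ene reaction then 2,3-sigmatropic shift) attacks the electron-rich trisubstituted alkene at its E-methyl group to give the (E)-allylic alcohol, while the aryl ketone, the carbonate and the arene are inert at room temperature.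

Step 9
Reactants: 15 methyl (8S)-4-[(tert-butoxycarbonyl)oxy]-8-[(2S,5E)-7-hydroxy-6-methylhept-5-en-2-yl]-3-methoxy-5-oxo-5,6,7,8-tetrahydronaphthalene-2-carboxylate
Product: 16 methyl (8S)-4-[(tert-butoxycarbonyl)oxy]-8-[(2S,6S)-7-hydroxy-6-methylheptan-2-yl]-3-methoxy-5-oxo-5,6,7,8-tetrahydronaphthalene-2-carboxylate
Conditions: Ru(OAc)2[(S)-BINAP] (1 mol %), H2 (100 atm), MeOH, 25 °C
Reagents that add atoms: none
Why: Noyori asymmetric hydrogenation of an allylic alcohol, in which the hydroxyl group binds ruthenium and the (S)-BINAP complex is expected to add H2 to the same alkene face, relative to the CH2OH anchor, as in the geraniol-to-(R)-citronellol case, which corresponds to 15S here, while the aryl ketone is not reduced by this carboxylate complex.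

Step 10
Reactants: 16 methyl (8S)-4-[(tert-butoxycarbonyl)oxy]-8-[(2S,6S)-7-hydroxy-6-methylheptan-2-yl]-3-methoxy-5-oxo-5,6,7,8-tetrahydronaphthalene-2-carboxylate
Product: 17 methyl (5RS,8S)-4-[(tert-butoxycarbonyl)oxy]-5-hydroxy-8-[(2S,6S)-7-hydroxy-6-methylheptan-2-yl]-3-methoxy-5,6,7,8-tetrahydronaphthalene-2-carboxylate
Conditions: BH3·THF, THF, 0 °C → rt; MeOH
Reagents that add atoms: none
Why: Borane reduction of the aryl ketone runs through a neutral alkoxyborane, so no free alkoxide arises to trigger carbonate transfer and the benzoate ester and aryl carbonate are untouched, and the C1 configuration is immaterial because C1 becomes planar in the next step.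

Step 11
Reactants: 17 methyl (5RS,8S)-4-[(tert-butoxycarbonyl)oxy]-5-hydroxy-8-[(2S,6S)-7-hydroxy-6-methylheptan-2-yl]-3-methoxy-5,6,7,8-tetrahydronaphthalene-2-carboxylate
Product: 20 methyl (5R,8S)-4-hydroxy-8-[(2S,6S)-7-hydroxy-6-methylheptan-2-yl]-3-methoxy-5-methyl-5,6,7,8-tetrahydronaphthalene-2-carboxylate, via benzylic carbonate 18 (not isolated), via quinone methide 19 (not isolated)
Conditions: MeMgBr (4.5 equiv), THF, −78 → −20 °C; aq. NH4Cl
Reagents that add atoms: methylmagnesium bromide, C[Mg]Br
Why: Ortho-quinone methide relay in which the C1 magnesium alkoxide takes over the Boc group, the phenoxide expels tert-butyl carbonate, and MeMgBr adds 1,4 at C1 pseudoaxially on the face opposite the pseudoaxial C4 chain (chair-like transition state that leaves both substituents clear of the peri groups), which sets C1 as R and restores the phenol.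

Compound list
1 | (S)-citronellal, (3S)-3,7-dimethyloct-6-enal | O=CC[C@@H](C)CCC=C(C)C | starting material
2 | methyl vinyl ketone (but-3-en-2-one) | CC(=O)C=C | starting material
3 | (2S)-2-[(2S)-6-methylhept-5-en-2-yl]-5-oxohexanal (keto aldehyde, not isolated) | CC(=O)CC[C@@H]([C@@H](C)CCC=C(C)C)C=O | intermediate
4 | (4S)-4-[(2S)-6-methylhept-5-en-2-yl]cyclohex-2-en-1-one | O=C1CC[C@@H]([C@@H](C)CCC=C(C)C)C=C1 | intermediate
5 | dimethyl oxalate | COC(=O)C(=O)OC | starting material
6 | methyl propanoate | CCC(=O)OC | starting material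
7 | dimethyl 2-methyl-3-oxobutanedioate (racemic, keto–enol mixture) | COC(=O)C(=O)C(C)C(=O)OC | intermediate
8 | dimethyl (2Z)-2-methoxy-3-methylbut-2-enedioate | COC(=O)/C(OC)=C(\C)C(=O)OC | intermediate
9 | dimethyl (2E)-2-(bromomethyl)-3-methoxybut-2-enedioate | COC(=O)/C(OC)=C(\CBr)C(=O)OC | intermediate
10 | dimethyl (2E)-2-methoxy-3-[(phenylsulfonyl)methyl]but-2-enedioate | COC(=O)/C(OC)=C(\CS(=O)(=O)c1ccccc1)C(=O)OC | intermediate
11 | Michael adduct, dimethyl (2E)-2-methoxy-3-{[(2S)-2-[(2S)-6-methylhept-5-en-2-yl]-5-oxocyclohexyl](phenylsulfonyl)methyl}but-2-enedioate (lithium enolate in the flask, epimers at the two new centres, not isolated) | O=C1CC[C@@H]([C@@H](C)CCC=C(C)C)C(C1)C(S(=O)(=O)c1ccccc1)/C(C(=O)OC)=C(/OC)C(=O)OC | intermediate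
12 | sulfonyl diketone, methyl (8S)-3-methoxy-8-[(2S)-6-methylhept-5-en-2-yl]-4,5-dioxo-1-(phenylsulfonyl)-1,4,4a,5,6,7,8,8a-octahydronaphthalene-2-carboxylate (epimers at C1, C4a, C8a, not isolated) | COC(=O)C1=C(OC)C(=O)C2C(=O)CC[C@@H]([C@@H](C)CCC=C(C)C)C2C1S(=O)(=O)c1ccccc1 | intermediate
13 | methyl (8S)-4-hydroxy-3-methoxy-8-[(2S)-6-methylhept-5-en-2-yl]-5-oxo-5,6,7,8-tetrahydronaphthalene-2-carboxylate | COC(=O)c1cc2c(c(O)c1OC)C(=O)CC[C@H]2[C@@H](C)CCC=C(C)C | intermediate
14 | methyl (8S)-4-[(tert-butoxycarbonyl)oxy]-3-methoxy-8-[(2S)-6-methylhept-5-en-2-yl]-5-oxo-5,6,7,8-tetrahydronaphthalene-2-carboxylate | COC(=O)c1cc2c(c(OC(=O)OC(C)(C)C)c1OC)C(=O)CC[C@H]2[C@@H](C)CCC=C(C)C | intermediate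
15 | methyl (8S)-4-[(tert-butoxycarbonyl)oxy]-8-[(2S,5E)-7-hydroxy-6-methylhept-5-en-2-yl]-3-methoxy-5-oxo-5,6,7,8-tetrahydronaphthalene-2-carboxylate | COC(=O)c1cc2c(c(OC(=O)OC(C)(C)C)c1OC)C(=O)CC[C@H]2[C@@H](C)CC/C=C(\C)CO | intermediate
16 | methyl (8S)-4-[(tert-butoxycarbonyl)oxy]-8-[(2S,6S)-7-hydroxy-6-methylheptan-2-yl]-3-methoxy-5-oxo-5,6,7,8-tetrahydronaphthalene-2-carboxylate | COC(=O)c1cc2c(c(OC(=O)OC(C)(C)C)c1OC)C(=O)CC[C@H]2[C@@H](C)CCC[C@H](C)CO | intermediate
17 | methyl (5RS,8S)-4-[(tert-butoxycarbonyl)oxy]-5-hydroxy-8-[(2S,6S)-7-hydroxy-6-methylheptan-2-yl]-3-methoxy-5,6,7,8-tetrahydronaphthalene-2-carboxylate (C5 epimers) | COC(=O)c1cc2c(c(OC(=O)OC(C)(C)C)c1OC)C(O)CC[C@H]2[C@@H](C)CCC[C@H](C)CO | intermediate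
18 | benzylic carbonate, methyl (5RS,8S)-5-[(tert-butoxycarbonyl)oxy]-4-hydroxy-8-[(2S,6S)-7-hydroxy-6-methylheptan-2-yl]-3-methoxy-5,6,7,8-tetrahydronaphthalene-2-carboxylate (magnesium salt in the flask, not isolated) | COC(=O)c1cc2c(c(O)c1OC)C(OC(=O)OC(C)(C)C)CC[C@H]2[C@@H](C)CCC[C@H](C)CO | intermediate
19 | quinone methide, methyl (8S)-8-[(2S,6S)-7-hydroxy-6-methylheptan-2-yl]-3-methoxy-4-oxo-4,6,7,8-tetrahydronaphthalene-2-carboxylate (magnesium alkoxide in the flask, not isolated) | COC(=O)C1=C(OC)C(=O)C2=CCC[C@@H]([C@@H](C)CCC[C@H](C)CO)C2=C1 | intermediate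
20 | methyl (5R,8S)-4-hydroxy-8-[(2S,6S)-7-hydroxy-6-methylheptan-2-yl]-3-methoxy-5-methyl-5,6,7,8-tetrahydronaphthalene-2-carboxylate | COC(=O)c1cc2c(c(O)c1OC)[C@H](C)CC[C@H]2[C@@H](C)CCC[C@H](C)CO | target

Total step count: 11. Longest linear sequence: 10 steps (steps 2–5, then 6–11); the enone branch adds one step.

Steps most likely to fail

Step 6 (the step labelled as a new method). Three processes may go wrong: the enolate formed after conjugate addition may acylate on the C6 ester and close a five-membered ring; the addition at the hindered C4a may stall or revert; and loss of sulfinate may lag, leaving non-aromatic diketone. A fallback by known cycloaddition chemistry sets out from enone 4 and enol ether 8 and comes back at 13. Alpha-iodination of 4 (I2, pyridine, CH2Cl2) would give the iodo enone (4S)-2-iodo-4-[(2S)-6-methylhept-5-en-2-yl]cyclohex-2-en-1-one F1. Gamma-deprotonation of 8 with LiN(iPr)2 and O-silylation (Me3SiCl, THF, −78 °C) would give the silyl ketene acetal diene methyl 3,4-dimethoxy-2-methylidene-4-[(trimethylsilyl)oxy]but-3-enoate F2. Diels–Alder reaction of the two (toluene, 80 °C) joins the nucleophilic CH2 terminus of the diene to C4a and the acetal carbon to C8a, giving the iodo cycloadduct methyl (8S)-4a-iodo-3,4-dimethoxy-8-[(2S)-6-methylhept-5-en-2-yl]-5-oxo-4-[(trimethylsilyl)oxy]-1,4,4a,5,6,7,8,8a-octahydronaphthalene-2-carboxylate F3. DBU then removes HI across C8a–C4a, and dilute HCl unmasks the C8 ketone, whose dienone form tautomerises to 13. This is the established halo-enone/ketene-acetal-diene benzannulation with dehydrohalogenative aromatisation.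

Step 11. Facial discrimination in the methyl addition may be poor, the Grignard reagent may attack the C6 ester before the quinone methide is consumed, or the quinone methide may be lost by prototropy. A fallback under catalyst control sets out from 16 and comes back at 20. K2CO3 in MeOH would cleave the aryl carbonate to the keto phenol methyl (8S)-4-hydroxy-8-[(2S,6S)-7-hydroxy-6-methylheptan-2-yl]-3-methoxy-5-oxo-5,6,7,8-tetrahydronaphthalene-2-carboxylate F4. MeMgBr with CeCl3 (THF, −78 °C) would add to the ketone to give the tertiary carbinol methyl (5RS,8S)-4,5-dihydroxy-8-[(2S,6S)-7-hydroxy-6-methylheptan-2-yl]-3-methoxy-5-methyl-5,6,7,8-tetrahydronaphthalene-2-carboxylate F5. TsOH (toluene, 60 °C) would dehydrate it to the dihydronaphthalene methyl (8S)-4-hydroxy-8-[(2S,6S)-7-hydroxy-6-methylheptan-2-yl]-3-methoxy-5-methyl-7,8-dihydronaphthalene-2-carboxylate F6. Asymmetric hydrogenation with [Ir(cod)(tBu-PHOX)][B(3,5-(CF3)2C6H3)4], with the ligand antipode chosen so that hydrogen enters C1 on the face syn to the C4 chain, would then give 20.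

Step 9. Enantiofacial control may be weaker for a 2-methyl allylic alcohol than for the 3-methyl type, and alkene migration to the aldehyde may compete at low hydrogen pressure. A fallback through the carboxylic acid sets out from 15 and comes back at 17. MnO2 (CH2Cl2) would give the enal methyl (8S)-4-[(tert-butoxycarbonyl)oxy]-3-methoxy-8-[(2S,5E)-6-methyl-7-oxohept-5-en-2-yl]-5-oxo-5,6,7,8-tetrahydronaphthalene-2-carboxylate F7. Pinnick oxidation (NaClO2, NaH2PO4, 2-methylbut-2-ene) would give the enoic acid (2E,6S)-6-[(1S)-5-[(tert-butoxycarbonyl)oxy]-6-methoxy-7-(methoxycarbonyl)-4-oxo-1,2,3,4-tetrahydronaphthalen-1-yl]-2-methylhept-2-enoic acid F8. Ru(OAc)2[(S)-BINAP] and H2 in MeOH, the well-established carboxylate-directed hydrogenation of tiglic-acid-type substrates, would give the saturated acid (2S,6S)-6-[(1S)-5-[(tert-butoxycarbonyl)oxy]-6-methoxy-7-(methoxycarbonyl)-4-oxo-1,2,3,4-tetrahydronaphthalen-1-yl]-2-methylheptanoic acid F9. BH3·THF then reduces the acid and the C1 ketone together and delivers 17.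

Further compounds
F1 | step 6 | (4S)-2-iodo-4-[(2S)-6-methylhept-5-en-2-yl]cyclohex-2-en-1-one | O=C1CC[C@@H]([C@@H](C)CCC=C(C)C)C=C1I
F2 | step 6 | methyl 3,4-dimethoxy-2-methylidene-4-[(trimethylsilyl)oxy]but-3-enoate (alkene isomers) | C=C(C(=O)OC)C(OC)=C(OC)O[Si](C)(C)C
F3 | step 6 | methyl (8S)-4a-iodo-3,4-dimethoxy-8-[(2S)-6-methylhept-5-en-2-yl]-5-oxo-4-[(trimethylsilyl)oxy]-1,4,4a,5,6,7,8,8a-octahydronaphthalene-2-carboxylate | COC(=O)C1=C(OC)C(OC)(O[Si](C)(C)C)C2(I)C(=O)CC[C@@H]([C@@H](C)CCC=C(C)C)C2C1
F4 | step 11 | methyl (8S)-4-hydroxy-8-[(2S,6S)-7-hydroxy-6-methylheptan-2-yl]-3-methoxy-5-oxo-5,6,7,8-tetrahydronaphthalene-2-carboxylate | COC(=O)c1cc2c(c(O)c1OC)C(=O)CC[C@H]2[C@@H](C)CCC[C@H](C)CO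
F5 | step 11 | methyl (5RS,8S)-4,5-dihydroxy-8-[(2S,6S)-7-hydroxy-6-methylheptan-2-yl]-3-methoxy-5-methyl-5,6,7,8-tetrahydronaphthalene-2-carboxylate | COC(=O)c1cc2c(c(O)c1OC)C(C)(O)CC[C@H]2[C@@H](C)CCC[C@H](C)CO
F6 | step 11 | methyl (8S)-4-hydroxy-8-[(2S,6S)-7-hydroxy-6-methylheptan-2-yl]-3-methoxy-5-methyl-7,8-dihydronaphthalene-2-carboxylate | COC(=O)c1cc2c(c(O)c1OC)C(C)=CC[C@H]2[C@@H](C)CCC[C@H](C)CO
F7 | step 9 | methyl (8S)-4-[(tert-butoxycarbonyl)oxy]-3-methoxy-8-[(2S,5E)-6-methyl-7-oxohept-5-en-2-yl]-5-oxo-5,6,7,8-tetrahydronaphthalene-2-carboxylate | COC(=O)c1cc2c(c(OC(=O)OC(C)(C)C)c1OC)C(=O)CC[C@H]2[C@@H](C)CC/C=C(\C)C=O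
F8 | step 9 | (2E,6S)-6-[(1S)-5-[(tert-butoxycarbonyl)oxy]-6-methoxy-7-(methoxycarbonyl)-4-oxo-1,2,3,4-tetrahydronaphthalen-1-yl]-2-methylhept-2-enoic acid | COC(=O)c1cc2c(c(OC(=O)OC(C)(C)C)c1OC)C(=O)CC[C@H]2[C@@H](C)CC/C=C(\C)C(=O)O
F9 | step 9 | (2S,6S)-6-[(1S)-5-[(tert-butoxycarbonyl)oxy]-6-methoxy-7-(methoxycarbonyl)-4-oxo-1,2,3,4-tetrahydronaphthalen-1-yl]-2-methylheptanoic acid | COC(=O)c1cc2c(c(OC(=O)OC(C)(C)C)c1OC)C(=O)CC[C@H]2[C@@H](C)CCC[C@H](C)C(=O)O
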